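**Retrosynthetic overview**

1. C15=C15' is cut last (Wittig): acetylenic C20 phosphonium salt 21 (C1'–C15') plus triol C20 aldehyde 33 (C1–C15).
2. The strategy rests on C9'=C10': a trisubstituted E-alkene whose C9' carries the C19' methyl and is bonded directly to the C7'≡C8' alkyne on the C1'–C6' cyclohexene ring. It is read as the free alkyne end of ring 1,3-diyne 11 plus a methyl from Me3Al, with C10'–C11' closed in the same pot onto dienyl iodide 15.
3. Triol half: C6–C7 by Negishi coupling of the same enol triflate 6 with the C5 dienylzinc made from iodide 15 by iodine–lithium exchange; hydroxyl-directed syn epoxidation of C5=C6; anti hydration at C5 (sets C5 and C6); C5 phosphonate extension to C15.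
4. No ring is formed. Both six-membered carbocycles are the ketoisophorone ring, carried through (4R,6R)-actinol and triflate 6; ring C1'–C6' is used as made, ring C1–C6 is oxidised afterwards.

Key step: step 9

Remark: carotenoid numbering is used (primed = acetylenic end). The ring carbinol keeps one spatial arrangement throughout; it is 3R in the cyclohexene rings and 3S in the saturated triol ring only because the CIP priorities change. Compounds 1, 7, 12, 16 and 29 are taken as commercial. Polyene steps are run in dim light under argon.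

**Route**

Step 1
Reactants: 1 ketoisophorone
Product: 2 (6R)-levodione
Conditions: baker's yeast, sucrose, H2O, 30 °C
Reagents that add atoms: none
Why: The ene-reductase of fermenting yeast reduces only the enedione C=C and delivers hydrogen to one face, which should set C6 as R (biocatalytic conjugate reduction).

Step 2
Reactants: 2 (6R)-levodione
Product: 3 (4R,6R)-actinol
Conditions: H2, Raney Ni, MeOH, rt; recrystallisation
Reagents that add atoms: none
Why: Heterogeneous carbonyl hydrogenation should touch only the C4 ketone (C1 lies between a quaternary and a tertiary carbon) and add hydrogen from the face away from the axial C2 methyl, giving mainly the trans alcohol and so the 4R centre under substrate control; the minor cis epimer is removed by crystallisation.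

Step 3
Reactants: 3 (4R,6R)-actinol
Product: 4 (4R,6R)-4-(tert-butyldimethylsilyloxy)-2,2,6-trimethylcyclohexanone
Conditions: TBSCl, imidazole, DMF, rt
Reagents that add atoms: tert-butyldimethylsilyl chloride, CC(C)(C)[Si](C)(C)Cl
Why: Standard imidazole-mediated silylation of a secondary alcohol, which should leave the hindered ketone untouched.

Step 4
Reactants: 4 silyloxy ketone
Product: 6 (4R)-4-(tert-butyldimethylsilyloxy)-2,6,6-trimethylcyclohex-1-en-1-yl triflate, via lithium enolate 5 (not isolated)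
Conditions: LiN(iPr)2, THF, −78 °C; PhNTf2, −78 °C to rt
Reagents that add atoms: N-phenylbis(trifluoromethanesulfonimide), O=S(=O)(N(c1ccccc1)S(=O)(=O)C(F)(F)F)C(F)(F)F
Why: Only C6 carries an α-hydrogen, so deprotonation and O-sulfonylation of the enolate should give a single enol triflate; the C6 centre is erased on purpose and the silyloxy carbon stays as the only stereocentre.

Step 5
Reactants: 6 enol triflate; 7 1,4-bis(trimethylsilyl)buta-1,3-diyne
Product: 10 silyl-capped ring diyne, via lithium silylbutadiynide 8 (not isolated), via silylbutadiynylzinc chloride 9 (not isolated)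
Conditions: 7, MeLi·LiBr, THF, rt; ZnCl2, 0 °C; then 6, Pd(PPh3)4 (5 mol %), THF, rt to 50 °C
Reagents that add atoms: none
Why: Methyllithium cleaves one alkynyl–silicon bond of 7, and the zinc acetylide should couple with the alkenyl triflate under palladium catalysis (Negishi alkynylation) to form C6'–C7' without handling the volatile free diyne.

Step 6
Reactants: 10 silyl-capped ring diyne
Product: 11 ring 1,3-diyne, (R)-4-(buta-1,3-diynyl)-3,5,5-trimethylcyclohex-3-enyl TBS ether
Conditions: K2CO3 (cat.), MeOH/THF, rt; used at once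
Reagents that add atoms: none
Why: Methanolysis of the alkynyl C–Si bond is fast under carbonate catalysis, while the secondary silyl ether should survive.

Step 7
Reactants: 12 (E)-3-methylpent-2-en-4-yn-1-ol
Product: 13 TBS ether of 12
Conditions: TBSCl, imidazole, CH2Cl2, 0 °C to rt
Reagents that add atoms: tert-butyldimethylsilyl chloride, CC(C)(C)[Si](C)(C)Cl
Why: Routine silylation of a primary allylic alcohol.

Step 8
Reactants: 13 silylated enynol
Product: 15 (2E,4E)-5-iodo-3-methylpenta-2,4-dienyl TBS ether, via alkenylzirconocene chloride 14 (not isolated)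
Conditions: Cp2Zr(H)Cl, THF, rt, dark; I2, 0 °C
Reagents that add atoms: iodine, II
Why: Schwartz hydrozirconation adds Zr–H syn to the terminal alkyne with zirconium on the end carbon, and iodinolysis with retention should give the (E)-alkenyl iodide.

Step 9
Reactants: 11 ring 1,3-diyne; 16 trimethylaluminium; 15 dienyl iodide
Product: 19 bis-TBS ether of the acetylenic C20 half, via alkenylalane 17 (not isolated), via alkenylzinc chloride 18 (not isolated)
Conditions: 16 (2.5 equiv), Cp2ZrCl2 (25 mol %), ClCH2CH2Cl, 0 °C to rt; volatiles removed in vacuo; THF, ZnCl2 (1 equiv), 15, Pd(PPh3)4 (5 mol %), rt, dark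
Reagents that add atoms: trimethylaluminium 16, C[Al](C)C
Why: The Cp2ZrCl2/Me3Al pair forms a chloride-bridged Zr–CH3/Al species that adds methyl and metal syn across the terminal C9'≡C10' bond, methyl to the internal carbon C9' and aluminium to C10', giving alane 17 (zirconium-catalysed methylalumination). Zinc chloride relays the alkenyl group to the palladium that has inserted into the C–I bond of 15, and reductive elimination forms C10'–C11' with retention at both alkenes (Negishi coupling), so C8' and C11' end up trans. The closest known reaction type is the one-pot methylalumination and palladium coupling of terminal alkynes and conjugated enynes used for polyene chains; here the alkyne is the free end of a 1,3-diyne. No ring closes and no stereocentre is formed. The step needs methyl delivery to C9', syn addition and reaction at the terminal alkyne only: the first two are inherent to the carbometalation, and the internal C7'≡C8' bond is disubstituted and screened by the C1' gem-dimethyl and C5' methyl groups. Excess Me3Al is stripped before the coupling so that methyl transfer to palladium does not compete, and both silyl ethers should tolerate the Lewis acid.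

Step 10
Reactants: 19 bis-TBS ether
Product: 20 acetylenic C20 diol
Conditions: Bu4NF, THF, 0 °C to rt
Reagents that add atoms: none
Why: Fluoride cleaves both silyl ethers; nothing else in the enyne polyene is fluoride-sensitive.

Step 11
Reactants: 20 acetylenic C20 diol
Product: 21 acetylenic C20 triphenylphosphonium bromide
Conditions: PPh3·HBr, MeOH, rt, dark
Reagents that add atoms: triphenylphosphine hydrobromide, Br.P(c1ccccc1)(c1ccccc1)c1ccccc1
Why: The primary polyenylic alcohol ionises under HBr and the allylic cation is captured by PPh3 at the unhindered C15' terminus (classical carotenoid phosphonium salt formation), while the non-allylic ring hydroxyl should not react.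

Step 12
Reactants: 15 dienyl iodide; 6 enol triflate
Product: 24 bis-TBS ether of the C15 trienol, via dienyllithium 22 (not isolated), via dienylzinc chloride 23 (not isolated)
Conditions: 15, t-BuLi (2.0 equiv), Et2O, −78 °C; ZnCl2 in THF, −78 to 0 °C; then 6, Pd(PPh3)4 (5 mol %), THF, rt to 50 °C, dark
Reagents that add atoms: none
Why: Iodine–lithium exchange with t-BuLi on the (E)-alkenyl iodide keeps the alkene geometry, and transfer to zinc followed by Negishi coupling with the alkenyl triflate should form C6–C7 with the E geometry of C7=C8 and C9=C10 taken over from 15.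

Step 13
Reactants: 24 bis-TBS ether
Product: 25 C15 diol, (2E,4E)-5-[(4R)-4-hydroxy-2,6,6-trimethylcyclohex-1-enyl]-3-methylpenta-2,4-dien-1-ol
Conditions: Bu4NF, THF, rt
Reagents that add atoms: none
Why: Fluoride removes both silyl groups and so frees the ring hydroxyl needed as a directing group.

Step 14
Reactants: 25 C15 diol
Product: 26 C15 hydroxy dienal
Conditions: MnO2 (activated), CH2Cl2, rt
Reagents that add atoms: none
Why: MnO2 oxidises only the allylic primary alcohol; this removes an allylic directing group and makes the side chain electron-poor before the epoxidation.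

Step 15
Reactants: 26 C15 hydroxy dienal
Product: 27 syn-epoxy dienal, (3S,5S,6R)
Conditions: VO(acac)2 (5 mol %), t-BuOOH, CH2Cl2, 0 °C to rt
Reagents that add atoms: tert-butyl hydroperoxide, CC(C)(C)OO
Why: The homoallylic ring hydroxyl binds the vanadium alkylperoxide and delivers oxygen to its own face of the tetrasubstituted C5=C6 bond (hydroxyl-directed epoxidation), which should set C5 and C6 syn to the 3-OH, while the acceptor-substituted chain alkenes stay inert.

Step 16
Reactants: 27 syn-epoxy dienal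
Product: 28 C15 triol dienal, (3S,5R,6R)
Conditions: HClO4 (cat.), THF/H2O 1:1, 0 °C
Reagents that add atoms: water, O
Why: In the acid-catalysed epoxide hydrolysis C6 is neopentylic and its cation is deactivated by the dienal, so water should attack C5 anti to the oxirane oxygen in the trans-diaxial (Fürst–Plattner) sense, inverting C5 to R and keeping the C6–O bond (6R); the 3-OH sits on the oxirane face and cannot attack from behind.

Step 17
Reactants: 28 C15 triol dienal; 29 triethyl 3-methyl-4-phosphonocrotonate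
Product: 31 C20 triol ethyl ester, via sodium phosphonate carbanion 30 (not isolated)
Conditions: 29, NaN(SiMe3)2, THF, −78 °C; then 28, −78 to 0 °C
Reagents that add atoms: none
Why: Horner–Wadsworth–Emmons olefination with the vinylogous phosphonoacetate should form C11=C12 as E and give mainly the 13E ester; the stabilised carbanion is too weak a base to deprotonate the free alcohols.

Step 18
Reactants: 31 C20 triol ethyl ester
Product: 32 C20 tetraol
Conditions: iBu2AlH (excess), CH2Cl2, −78 °C; aq. potassium sodium tartrate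
Reagents that add atoms: none
Why: Aluminium hydride reduces the conjugated ester 1,2 to the allylic alcohol; the three hydroxyls only consume extra hydride, and the neutral work-up protects the acid-labile tertiary allylic carbinol.

Step 19
Reactants: 32 C20 tetraol
Product: 33 triol C20 aldehyde
Conditions: MnO2 (activated), CH2Cl2/acetone, rt, dark
Reagents that add atoms: none
Why: MnO2 oxidises the primary polyenylic alcohol selectively; the secondary ring carbinol is not allylic and the tertiary allylic one cannot be oxidised.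

Step 20
Reactants: 21 acetylenic C20 phosphonium bromide; 33 triol C20 aldehyde
Product: 36 heteroxanthin (target), via phosphorus ylide 34 (not isolated), via 15-cis isomer 35 (not isolated)
Conditions: NaOMe, MeOH/CH2Cl2, 0 °C to rt, dark; then EtOH, 70 °C, argon, dark
Reagents that add atoms: none
Why: Wittig olefination through ylide 34 should form C15=C15' as a Z/E mixture, and the hindered central Z bond of 35 relaxes thermally to the all-E polyene; the alkoxide base tolerates the four free hydroxyls, as is usual for hydroxylated carotenoid couplings.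

**Compound list**

1 | ketoisophorone | CC1=CC(=O)CC(C)(C)C1=O | starting material
2 | (6R)-levodione, (6R)-2,2,6-trimethylcyclohexane-1,4-dione | C[C@@H]1CC(=O)CC(C)(C)C1=O | intermediate
3 | (4R,6R)-actinol, (4R,6R)-4-hydroxy-2,2,6-trimethylcyclohexanone | C[C@@H]1C[C@@H](O)CC(C)(C)C1=O | intermediate
4 | (4R,6R)-4-(tert-butyldimethylsilyloxy)-2,2,6-trimethylcyclohexanone | C[C@@H]1C[C@@H](O[Si](C)(C)C(C)(C)C)CC(C)(C)C1=O | intermediate
5 | lithium (4R)-4-(tert-butyldimethylsilyloxy)-2,6,6-trimethylcyclohex-1-en-1-olate | CC1=C(O[Li])C(C)(C)C[C@H](O[Si](C)(C)C(C)(C)C)C1 | intermediate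
6 | (4R)-4-(tert-butyldimethylsilyloxy)-2,6,6-trimethylcyclohex-1-en-1-yl trifluoromethanesulfonate | CC1=C(OS(=O)(=O)C(F)(F)F)C(C)(C)C[C@H](O[Si](C)(C)C(C)(C)C)C1 | intermediate
7 | 1,4-bis(trimethylsilyl)buta-1,3-diyne | C[Si](C)(C)C#CC#C[Si](C)(C)C | starting material
8 | lithium 4-(trimethylsilyl)buta-1,3-diyn-1-ide | [Li]C#CC#C[Si](C)(C)C | intermediate
9 | chloro[4-(trimethylsilyl)buta-1,3-diyn-1-yl]zinc | Cl[Zn]C#CC#C[Si](C)(C)C | intermediate
10 | (R)-tert-butyldimethylsilyl ether of 3,5,5-trimethyl-4-[4-(trimethylsilyl)buta-1,3-diynyl]cyclohex-3-en-1-ol | CC1=C(C#CC#C[Si](C)(C)C)C(C)(C)C[C@H](O[Si](C)(C)C(C)(C)C)C1 | intermediate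
11 | (R)-tert-butyldimethylsilyl ether of 4-(buta-1,3-diynyl)-3,5,5-trimethylcyclohex-3-en-1-ol (ring 1,3-diyne) | CC1=C(C#CC#C)C(C)(C)C[C@H](O[Si](C)(C)C(C)(C)C)C1 | intermediate
12 | (E)-3-methylpent-2-en-4-yn-1-ol | C#C/C(C)=C/CO | starting material
13 | tert-butyldimethylsilyl ether of (E)-3-methylpent-2-en-4-yn-1-ol | C#C/C(C)=C/CO[Si](C)(C)C(C)(C)C | intermediate
14 | chlorobis(cyclopentadienyl)[(1E,3E)-5-(tert-butyldimethylsilyloxy)-3-methylpenta-1,3-dienyl]zirconium (cyclopentadienyl rings drawn σ-bonded) | Cl[Zr](/C=C/C(C)=C/CO[Si](C)(C)C(C)(C)C)(C1C=CC=C1)C1C=CC=C1 | intermediate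
15 | tert-butyldimethylsilyl ether of (2E,4E)-5-iodo-3-methylpenta-2,4-dien-1-ol | I/C=C/C(C)=C/CO[Si](C)(C)C(C)(C)C | intermediate
16 | trimethylaluminium | C[Al](C)C | starting material
17 | dimethyl[(E)-2-methyl-4-[(4R)-4-(tert-butyldimethylsilyloxy)-2,6,6-trimethylcyclohex-1-enyl]but-1-en-3-ynyl]alane | CC1=C(C#C/C(C)=C/[Al](C)C)C(C)(C)C[C@H](O[Si](C)(C)C(C)(C)C)C1 | intermediate
18 | chloro[(E)-2-methyl-4-[(4R)-4-(tert-butyldimethylsilyloxy)-2,6,6-trimethylcyclohex-1-enyl]but-1-en-3-ynyl]zinc | CC1=C(C#C/C(C)=C/[Zn]Cl)C(C)(C)C[C@H](O[Si](C)(C)C(C)(C)C)C1 | intermediate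
19 | bis(tert-butyldimethylsilyl) ether of (2E,4E,6E)-9-[(4R)-4-hydroxy-2,6,6-trimethylcyclohex-1-enyl]-3,7-dimethylnona-2,4,6-trien-8-yn-1-ol | CC1=C(C#C/C(C)=C/C=C/C(C)=C/CO[Si](C)(C)C(C)(C)C)C(C)(C)C[C@H](O[Si](C)(C)C(C)(C)C)C1 | intermediate
20 | (2E,4E,6E)-9-[(4R)-4-hydroxy-2,6,6-trimethylcyclohex-1-enyl]-3,7-dimethylnona-2,4,6-trien-8-yn-1-ol | CC1=C(C#C/C(C)=C/C=C/C(C)=C/CO)C(C)(C)C[C@H](O)C1 | intermediate
21 | [(2E,4E,6E)-9-[(4R)-4-hydroxy-2,6,6-trimethylcyclohex-1-enyl]-3,7-dimethylnona-2,4,6-trien-8-ynyl]triphenylphosphonium bromide | CC1=C(C#C/C(C)=C/C=C/C(C)=C/C[P+](c2ccccc2)(c2ccccc2)c2ccccc2)C(C)(C)C[C@H](O)C1.[Br-] | intermediate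
22 | [(1E,3E)-5-(tert-butyldimethylsilyloxy)-3-methylpenta-1,3-dienyl]lithium | [Li]/C=C/C(C)=C/CO[Si](C)(C)C(C)(C)C | intermediate
23 | chloro[(1E,3E)-5-(tert-butyldimethylsilyloxy)-3-methylpenta-1,3-dienyl]zinc | Cl[Zn]/C=C/C(C)=C/CO[Si](C)(C)C(C)(C)C | intermediate
24 | bis(tert-butyldimethylsilyl) ether of (2E,4E)-5-[(4R)-4-hydroxy-2,6,6-trimethylcyclohex-1-enyl]-3-methylpenta-2,4-dien-1-ol | CC1=C(/C=C/C(C)=C/CO[Si](C)(C)C(C)(C)C)C(C)(C)C[C@H](O[Si](C)(C)C(C)(C)C)C1 | intermediate
25 | (2E,4E)-5-[(4R)-4-hydroxy-2,6,6-trimethylcyclohex-1-enyl]-3-methylpenta-2,4-dien-1-ol | CC1=C(/C=C/C(C)=C/CO)C(C)(C)C[C@H](O)C1 | intermediate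
26 | (2E,4E)-5-[(4R)-4-hydroxy-2,6,6-trimethylcyclohex-1-enyl]-3-methylpenta-2,4-dienal | CC1=C(/C=C/C(C)=C/C=O)C(C)(C)C[C@H](O)C1 | intermediate
27 | (2E,4E)-5-[(1R,4S,6S)-4-hydroxy-2,2,6-trimethyl-7-oxabicyclo[4.1.0]heptan-1-yl]-3-methylpenta-2,4-dienal | C[C@]12C[C@@H](O)CC(C)(C)[C@]1(O2)/C=C/C(C)=C/C=O | intermediate
28 | (2E,4E)-3-methyl-5-[(1R,2R,4S)-1,2,4-trihydroxy-2,6,6-trimethylcyclohexyl]penta-2,4-dienal | O=C/C=C(C)/C=C/[C@@]1(O)C(C)(C)C[C@H](O)C[C@@]1(C)O | intermediate
29 | triethyl 3-methyl-4-phosphonocrotonate (E/Z mixture) | CCOC(=O)C=C(C)CP(=O)(OCC)OCC | starting material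
30 | sodium salt of the carbanion of 29 | CCOC(=O)C=C(C)[CH-]P(=O)(OCC)OCC.[Na+] | intermediate
31 | ethyl (2E,4E,6E,8E)-3,7-dimethyl-9-[(1R,2R,4S)-1,2,4-trihydroxy-2,6,6-trimethylcyclohexyl]nona-2,4,6,8-tetraenoate | CCOC(=O)/C=C(C)/C=C/C=C(C)/C=C/[C@@]1(O)C(C)(C)C[C@H](O)C[C@@]1(C)O | intermediate
32 | (1R,2R,4S)-1-[(1E,3E,5E,7E)-9-hydroxy-3,7-dimethylnona-1,3,5,7-tetraenyl]-2,6,6-trimethylcyclohexane-1,2,4-triol | OC/C=C(C)/C=C/C=C(C)/C=C/[C@@]1(O)C(C)(C)C[C@H](O)C[C@@]1(C)O | intermediate
33 | (2E,4E,6E,8E)-3,7-dimethyl-9-[(1R,2R,4S)-1,2,4-trihydroxy-2,6,6-trimethylcyclohexyl]nona-2,4,6,8-tetraenal | O=C/C=C(C)/C=C/C=C(C)/C=C/[C@@]1(O)C(C)(C)C[C@H](O)C[C@@]1(C)O | intermediate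
34 | triphenylphosphonium ylide of 21 | CC1=C(C#C/C(C)=C/C=C/C(C)=C/C=P(c2ccccc2)(c2ccccc2)c2ccccc2)C(C)(C)C[C@H](O)C1 | intermediate
35 | (15Z)-isomer of the target | CC1=C(C#C/C(C)=C/C=C/C(C)=C/C=C\C=C(C)\C=C\C=C(C)\C=C\[C@@]2(O)C(C)(C)C[C@H](O)C[C@@]2(C)O)C(C)(C)C[C@H](O)C1 | intermediate
36 | heteroxanthin, (3S,5R,6R,3'R)-7',8'-didehydro-5,6-dihydro-β,β-carotene-3,5,6,3'-tetrol | CC1=C(C#C/C(C)=C/C=C/C(C)=C/C=C/C=C(C)/C=C/C=C(C)/C=C/[C@@]2(O)C(C)(C)C[C@H](O)C[C@@]2(C)O)C(C)(C)C[C@H](O)C1 | target

**Step count**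

Total: 20 steps. Longest linear sequence: 13 steps (steps 1–4, 12–19, 20).

**Steps most likely to fail, with fallbacks**

Step 9. Me3Al may deprotonate the acidic diynyl C–H instead of adding across it, or the conjugated second triple bond may take part in further addition or oligomerisation, so that too little alane reaches the coupling. The fallback takes the C9'=C10' alkene ready-made from enynol 12. It sets out from triflate 6 and enynol 12. Sonogashira coupling (Pd(PPh3)4, CuI, iPr2NH, THF) should give the silylated C15 enynol F1. MnO2 oxidation gives the C15 ynenal F2. Horner–Wadsworth–Emmons reaction with phosphonate 29 (NaN(SiMe3)2, THF, −78 °C) gives the silylated C20 ester F3. Reduction with iBu2AlH gives the silylated C20 alcohol F4, and Bu4NF brings the sequence back to the route at diol 20.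

Step 16. The oxirane may ionise toward C6, or the developing C5 cation may contract the ring or eliminate faster than water adds anti at C5, which would erode the regio- and stereocontrol of the diol. The fallback runs the same epoxidation and hydration one vinylogue shorter, on an enone in which C6 is deactivated more strongly. It sets out from triflate 6. Heck reaction with methyl vinyl ketone (Pd(OAc)2, PPh3, Et3N, DMF) should give silylated 3-hydroxy-β-ionone F5, and Bu4NF gives (3R)-3-hydroxy-β-ionone F6. VO(acac)2 and t-BuOOH give the syn-epoxy ionone F7, and dilute HClO4 in aqueous THF gives the triol ionone F8. Olefination with diethyl cyanomethylphosphonate (NaH, THF) gives the triol dienenitrile F9 after removal of the 9Z isomer, and iBu2AlH reduction returns to the route at 28.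

Step 20. The olefination may be unselective at C15=C15', the heating may also equilibrate C9'=C10' next to the alkyne, and the hydroxylated aldehyde may degrade under alkoxide. The fallback forms the central bond E-selectively at low temperature with a phosphonate. It sets out from diol 20. Appel bromination of the primary allylic hydroxyl (CBr4, PPh3, CH2Cl2, −20 °C) gives the C20 allylic bromide F10. Arbuzov reaction with P(OEt)3 at 80 °C gives the C20 diethyl phosphonate F11. Horner–Wadsworth–Emmons reaction with aldehyde 33 (NaN(SiMe3)2 in excess, THF, −78 to 0 °C) comes back to the route at target 36.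

**Further compounds**

F1 | step 9 | (E)-5-[(4R)-4-(tert-butyldimethylsilyloxy)-2,6,6-trimethylcyclohex-1-enyl]-3-methylpent-2-en-4-yn-1-ol | CC1=C(C#C/C(C)=C/CO)C(C)(C)C[C@H](O[Si](C)(C)C(C)(C)C)C1
F2 | step 9 | (E)-5-[(4R)-4-(tert-butyldimethylsilyloxy)-2,6,6-trimethylcyclohex-1-enyl]-3-methylpent-2-en-4-ynal | CC1=C(C#C/C(C)=C/C=O)C(C)(C)C[C@H](O[Si](C)(C)C(C)(C)C)C1
F3 | step 9 | ethyl (2E,4E,6E)-9-[(4R)-4-(tert-butyldimethylsilyloxy)-2,6,6-trimethylcyclohex-1-enyl]-3,7-dimethylnona-2,4,6-trien-8-ynoate | CC1=C(C#C/C(C)=C/C=C/C(C)=C/C(=O)OCC)C(C)(C)C[C@H](O[Si](C)(C)C(C)(C)C)C1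
F4 | step 9 | (2E,4E,6E)-9-[(4R)-4-(tert-butyldimethylsilyloxy)-2,6,6-trimethylcyclohex-1-enyl]-3,7-dimethylnona-2,4,6-trien-8-yn-1-ol | CC1=C(C#C/C(C)=C/C=C/C(C)=C/CO)C(C)(C)C[C@H](O[Si](C)(C)C(C)(C)C)C1
F5 | step 16 | (E)-4-[(4R)-4-(tert-butyldimethylsilyloxy)-2,6,6-trimethylcyclohex-1-enyl]but-3-en-2-one | CC1=C(/C=C/C(C)=O)C(C)(C)C[C@H](O[Si](C)(C)C(C)(C)C)C1
F6 | step 16 | (3R)-3-hydroxy-β-ionone | CC1=C(/C=C/C(C)=O)C(C)(C)C[C@H](O)C1
F7 | step 16 | (E)-4-[(1R,4S,6S)-4-hydroxy-2,2,6-trimethyl-7-oxabicyclo[4.1.0]heptan-1-yl]but-3-en-2-one | C[C@]12C[C@@H](O)CC(C)(C)[C@]1(O2)/C=C/C(C)=O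
F8 | step 16 | (E)-4-[(1R,2R,4S)-1,2,4-trihydroxy-2,6,6-trimethylcyclohexyl]but-3-en-2-one | CC(=O)/C=C/[C@@]1(O)C(C)(C)C[C@H](O)C[C@@]1(C)O
F9 | step 16 | (2E,4E)-3-methyl-5-[(1R,2R,4S)-1,2,4-trihydroxy-2,6,6-trimethylcyclohexyl]penta-2,4-dienenitrile | N#C/C=C(C)/C=C/[C@@]1(O)C(C)(C)C[C@H](O)C[C@@]1(C)O
F10 | step 20 | (1R)-4-[(3E,5E,7E)-9-bromo-3,7-dimethylnona-3,5,7-trien-1-ynyl]-3,5,5-trimethylcyclohex-3-en-1-ol | CC1=C(C#C/C(C)=C/C=C/C(C)=C/CBr)C(C)(C)C[C@H](O)C1
F11 | step 20 | diethyl [(2E,4E,6E)-9-[(4R)-4-hydroxy-2,6,6-trimethylcyclohex-1-enyl]-3,7-dimethylnona-2,4,6-trien-8-ynyl]phosphonate | CC1=C(C#C/C(C)=C/C=C/C(C)=C/CP(=O)(OCC)OCC)C(C)(C)C[C@H](O)C1
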